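**Retrosynthetic overview**

1. Target 15 ⇒ Shi epoxidation of the C-7 prenyl group of alcohol 14 ⇒ MeMgBr addition to methyl ketone 13 (benzofuran numbering throughout; the oxirane is made last).
2. Key disconnection in 13: the C-3–C-3a bond (ring CH2 to the quaternary carbon) of the dihydrofuran ring, leading back to the flat, Cs-symmetric aryl vinyl ether 10, a 2-aryloxy enone. A copper-controlled dearomative 6π photocyclisation closes the furan ring onto the six-membered ring, creates C-3a, makes the two prenyl groups different and leaves the acetyl group that becomes CMe2OH.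
3. Enabling feature: the ether oxygen O-1 sits on C-7a between two prenylated ortho carbons (C-3a and C-7 carry no hydrogen, so the ylide cannot re-aromatise), and the phloroglucinol oxygens on C-4 and C-6 can shed an acetyl group so that the oxocarbenium ion collapses to the vinylogous ester/β-triketone.
4. 10 ⇐ deoxycohumulone 5 (para-O-alkylation with chloroacetone, acetylation, Mannich methylenation) ⇐ phloroglucinol + isobutyryl chloride + prenyl bromide.
5. Ring order: six-membered carbocycle (from the arene) → dihydrofuran (step 6) → oxirane (step 8).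

Key step: step 6

Assumption: the β-triketone compounds 13–15 are written as the tautomer of the target SMILES, and the ligand antipode that leads to the (3aR) series, to be identified by a first run, is used in step 6.

**Route**

Step 1
Reactants: 1 phloroglucinol; 2 isobutyryl chloride
Product: 3 2-methyl-1-(2,4,6-trihydroxyphenyl)propan-1-one (phloroisobutyrophenone)
Conditions: AlCl3 (3.5 equiv), PhNO2, 0 to 65 °C; aq. HCl
Reagents that add atoms: none
Why: Friedel–Crafts C-acylation of the very electron-rich arene stops after one acyl group because the chelated aryl ketone is deactivated; no stereocentre is formed.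

Step 2
Reactants: 3 phloroisobutyrophenone; 4 prenyl bromide (1-bromo-3-methylbut-2-ene)
Product: 5 deoxycohumulone, 2-methyl-1-[2,4,6-trihydroxy-3,5-bis(3-methylbut-2-en-1-yl)phenyl]propan-1-one
Conditions: 4 (2.1 equiv), 10% aq. KOH, 0 °C, under argon; then acidify
Reagents that add atoms: none
Why: Friedel–Crafts-type C-allylation of the ambident phenolate in water, where the oxygens are solvated, takes place at the two free ring carbons, the usual entry to 3,5-diprenyl acylphloroglucinols; no stereocentre is formed.

Step 3
Reactants: 5 deoxycohumulone; 6 chloroacetone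
Product: 7 1-[3,5-dihydroxy-4-(2-methylpropanoyl)-2,6-bis(3-methylbut-2-en-1-yl)phenoxy]propan-2-one
Conditions: 6 (1.1 equiv), K2CO3 (1.1 equiv), KI (cat.), acetone, 40 °C, under argon
Reagents that add atoms: none
Why: Williamson ether synthesis at the 4-OH, the most acidic hydroxyl (para to the acyl group) and the only one not hydrogen-bonded to the ketone, with the hard α-chloro ketone in a dipolar aprotic medium favouring O- over C-alkylation; no stereocentre is formed.

Step 4
Reactants: 7 aryloxyacetone
Product: 8 2-(2-methylpropanoyl)-4,6-bis(3-methylbut-2-en-1-yl)-5-(2-oxopropoxy)-1,3-phenylene diacetate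
Conditions: Ac2O (3 equiv), Et3N, DMAP (cat.), CH2Cl2, 0 °C to rt
Reagents that add atoms: acetic anhydride, CC(=O)OC(C)=O
Why: DMAP-catalysed O-acetylation of the two remaining phenols removes the acidic, chelating sites that would compete for the Lewis acid in step 6 and turns both oxygens into acyl donors for the collapse of the oxocarbenium ion; no stereocentre is formed.

Step 5
Reactants: 8 diacetate
Product: 10 2-(2-methylpropanoyl)-4,6-bis(3-methylbut-2-en-1-yl)-5-[(3-oxobut-1-en-2-yl)oxy]-1,3-phenylene diacetate, via Mannich base hydroiodide 9 (not isolated)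
Conditions: CH2=NMe2+ I− (2 equiv), MeCN, 60 °C; SiO2 filtration
Reagents that add atoms: N,N-dimethylmethyleneiminium iodide, C=[N+](C)C.[I-]
Why: Mannich α-methylenation, in which the ketone enolises towards the oxygen-bearing CH2, the iminium ion adds there and the β-ammonium ketone loses dimethylamine on heating (E1cB) to give the 2-aryloxy enone; the aryl acetates survive because the amine leaves only as its hydroiodide, and the stereocentre of racemic 9 is lost again.

Step 6
Reactants: 10 aryl vinyl ether (2-aryloxy enone)
Product: 13 (2S,3aR)-2-acetyl-4-hydroxy-3a,7-bis(3-methylbut-2-en-1-yl)-5-(2-methylpropanoyl)-3,3a-dihydro-1-benzofuran-6(2H)-one, via carbonyl ylide 11 (not isolated), via cis enol acetate 12 (not isolated)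
Conditions: Cu(ClO4)2·6H2O (0.5 equiv), t-Bu-box (0.55 equiv, enantiomer giving the 3aR ketone 13), CH2Cl2 (5 mM, degassed), 385 nm LED, −40 °C; then K2CO3 (3 equiv), MeOH, 0 °C to rt; pH 4 buffer
Reagents that add atoms: none
Why: Proposed new method: chelation of the 2-aryloxy enone by the divalent copper–bisoxazoline complex (carbonyl and ether oxygen) fixes the s-cis aryl–O–C=CH2 geometry, and excitation triggers a conrotatory 6π electrocyclisation (oxygen lone pair, vinyl C=C and one aryl C=C) that joins the enone CH2 to a prenyl-bearing ortho carbon to give carbonyl ylide 11; its carbanion is protonated by the water of the copper salt, the O-acetyl oxocarbenium ion then hands the acetyl group on the oxygen at C-6 to water (giving 12), and K2CO3/MeOH removes the second acetyl group and equilibrates C-2. The closest known reaction type is the heteroatom-directed photoarylation of 2-aryloxy enones to dihydrobenzofurans, including its enantioselective variant mediated by a chiral copper–bisoxazoline Lewis acid, where the ylide ends by a 1,4-hydrogen shift that restores the arene; in 10 both ortho carbons carry prenyl groups, so no hydrogen can shift and the ring must stay dearomatised. The dihydrofuran ring is closed in the 6π electrocyclic mode, formally a 5-endo-trig closure that is not available to the thermal Michael reaction. C-3a is controlled by the ligand, since the two enantiotopic ortho carbons lie above and below the chelate plane and the tert-butyl groups decide which of them rotates onto the CH2 terminus; C-2 is controlled thermodynamically, since kinetic protonation anti to the prenyl group gives the cis ketone and base equilibration puts the acetyl group pseudo-equatorial and trans to the pseudo-axial prenyl group. The step needs ring closure to outrun [2+2] addition of the excited enone to a prenyl double bond and return of the ylide to 10, which the enforced contact of CH2 and ortho carbon in the chelate, the low temperature and the fast protonation by water should secure, and it needs no regiocontrol because 10 is Cs-symmetric.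

Step 7
Reactants: 13 methyl ketone
Product: 14 (2S,3aR)-4-hydroxy-2-(2-hydroxypropan-2-yl)-3a,7-bis(3-methylbut-2-en-1-yl)-5-(2-methylpropanoyl)-3,3a-dihydro-1-benzofuran-6(2H)-one
Conditions: MeMgBr (4 equiv), CeCl3 (4 equiv), THF, −78 to −40 °C; aq. NH4Cl
Reagents that add atoms: methylmagnesium bromide, C[Mg]Br
Why: Grignard-type 1,2-addition of the organocerium reagent to the chelation-activated α-alkoxy methyl ketone, in which the first equivalent turns the β-triketone into its unreactive enolate and C-2, already in its more stable configuration in 13, is carried through unchanged; no new stereocentre is formed.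

Step 8
Reactants: 14 tertiary alcohol
Product: 15 (2S,3aR)-7-{[(2R)-3,3-dimethyloxiran-2-yl]methyl}-4-hydroxy-2-(2-hydroxypropan-2-yl)-3a-(3-methylbut-2-en-1-yl)-5-(2-methylpropanoyl)-3,3a-dihydro-1-benzofuran-6(2H)-one (target)
Conditions: D-fructose-derived ketone of the Shi epoxidation (0.3 equiv), KHSO5 (as Oxone, 1.1 equiv), K2CO3, Bu4NHSO4 (cat.), MeCN/dimethoxymethane/aq. Na2B4O7–Na2EDTA buffer, 0 °C; work-up at pH 7, Et3N-deactivated SiO2
Reagents that add atoms: potassium peroxymonosulfate, [K+].[O-]S(=O)(=O)OO
Why: Shi asymmetric epoxidation, in which the dioxirane of the D-fructose-derived ketone transfers oxygen through a spiro transition state to the face of the trisubstituted olefin that gives the (R)-oxirane, and with one equivalent of oxidant the exposed in-plane C-7 prenyl group should react ahead of the pseudo-axial, neopentyl-type prenyl group on the quaternary C-3a.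

**Compound list**

1 | phloroglucinol (benzene-1,3,5-triol) | Oc1cc(O)cc(O)c1 | starting material
2 | isobutyryl chloride (2-methylpropanoyl chloride) | CC(C)C(Cl)=O | starting material
3 | phloroisobutyrophenone, 2-methyl-1-(2,4,6-trihydroxyphenyl)propan-1-one | CC(C)C(=O)c1c(O)cc(O)cc1O | intermediate
4 | prenyl bromide (1-bromo-3-methylbut-2-ene) | CC(C)=CCBr | starting material
5 | deoxycohumulone, 2-methyl-1-[2,4,6-trihydroxy-3,5-bis(3-methylbut-2-en-1-yl)phenyl]propan-1-one | CC(C)C(=O)c1c(O)c(CC=C(C)C)c(O)c(CC=C(C)C)c1O | intermediate
6 | chloroacetone (1-chloropropan-2-one) | CC(=O)CCl | starting material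
7 | 1-[3,5-dihydroxy-4-(2-methylpropanoyl)-2,6-bis(3-methylbut-2-en-1-yl)phenoxy]propan-2-one | CC(C)C(=O)c1c(O)c(CC=C(C)C)c(OCC(C)=O)c(CC=C(C)C)c1O | intermediate
8 | 2-(2-methylpropanoyl)-4,6-bis(3-methylbut-2-en-1-yl)-5-(2-oxopropoxy)-1,3-phenylene diacetate | CC(C)C(=O)c1c(OC(C)=O)c(CC=C(C)C)c(OCC(C)=O)c(CC=C(C)C)c1OC(C)=O | intermediate
9 | Mannich base hydroiodide, 5-{[1-(dimethylamino)-3-oxobutan-2-yl]oxy}-2-(2-methylpropanoyl)-4,6-bis(3-methylbut-2-en-1-yl)-1,3-phenylene diacetate hydroiodide (racemic, not isolated) | CC(C)C(=O)c1c(OC(C)=O)c(CC=C(C)C)c(OC(C[NH+](C)C)C(C)=O)c(CC=C(C)C)c1OC(C)=O.[I-] | intermediate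
10 | 2-(2-methylpropanoyl)-4,6-bis(3-methylbut-2-en-1-yl)-5-[(3-oxobut-1-en-2-yl)oxy]-1,3-phenylene diacetate | CC(C)C(=O)c1c(OC(C)=O)c(CC=C(C)C)c(OC(=C)C(C)=O)c(CC=C(C)C)c1OC(C)=O | intermediate
11 | carbonyl ylide (oxonium/carbanion zwitterion) formed by C-3–C-3a bond formation, 4,6-diacetoxy, C-3a arranged as in 13 (not isolated) | CC(C)=CC[C@]12C[C-](C(C)=O)[O+]=C1C(CC=C(C)C)=C(OC(C)=O)C(C(=O)C(C)C)=C2OC(C)=O | intermediate
12 | (2R,3aS)-2-acetyl-3a,7-bis(3-methylbut-2-en-1-yl)-5-(2-methylpropanoyl)-6-oxo-2,3,3a,6-tetrahydro-1-benzofuran-4-yl acetate; acetyl cis to the 3a-prenyl group, C-3a arranged in space as in 13 (its descriptor changes only through the O-acetyl group) (not isolated) | CC(C)=CC[C@]12C[C@H](C(C)=O)OC1=C(CC=C(C)C)C(=O)C(C(=O)C(C)C)=C2OC(C)=O | intermediate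
13 | (2S,3aR)-2-acetyl-4-hydroxy-3a,7-bis(3-methylbut-2-en-1-yl)-5-(2-methylpropanoyl)-3,3a-dihydro-1-benzofuran-6(2H)-one; acetyl trans to the 3a-prenyl group | CC(C)=CC[C@]12C[C@@H](C(C)=O)OC1=C(CC=C(C)C)C(=O)C(C(=O)C(C)C)=C2O | intermediate
14 | (2S,3aR)-4-hydroxy-2-(2-hydroxypropan-2-yl)-3a,7-bis(3-methylbut-2-en-1-yl)-5-(2-methylpropanoyl)-3,3a-dihydro-1-benzofuran-6(2H)-one | CC(C)=CC[C@]12C[C@@H](C(C)(C)O)OC1=C(CC=C(C)C)C(=O)C(C(=O)C(C)C)=C2O | intermediate
15 | (2S,3aR)-7-{[(2R)-3,3-dimethyloxiran-2-yl]methyl}-4-hydroxy-2-(2-hydroxypropan-2-yl)-3a-(3-methylbut-2-en-1-yl)-5-(2-methylpropanoyl)-3,3a-dihydro-1-benzofuran-6(2H)-one | CC(C)=CC[C@]12C[C@@H](C(C)(C)O)OC1=C(C[C@H]1OC1(C)C)C(=O)C(C(=O)C(C)C)=C2O | target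

**Step count**

Total step count: 8. Longest linear sequence: 8 steps (from phloroglucinol 1).

**Steps most likely to fail**

1. Step 6 (proposed new method). The ylide may return to the aryl vinyl ether without being trapped. The excited enone may add [2+2] to an ortho prenyl double bond. The copper complex may discriminate the two ortho carbons poorly, and acetyl loss from the oxocarbenium ion may be slow. Fallback with known chemistry, setting out from 5 and coming back at 14: a third C-prenylation of 5 with prenyl bromide 4 (NaOMe, MeOH, 0 °C; alkylative dearomatisation) should give colupulone F1. Shi epoxidation of F1 with one equivalent of KHSO5 and the D-fructose-derived ketone should epoxidise one of the two geminal prenyl groups to the (R)-epoxide F2, beside its C-6 epimer and the epoxide of the ring prenyl group. PPTS in CH2Cl2 should then let the neighbouring enol oxygen open the epoxide 5-exo with inversion, closing the dihydrofuran ring through its O–C-2 bond to give 14. Compound 14 is separated from its 3a-epimer and regioisomers by chromatography.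

2. Step 8. Oxygen may be transferred to the 3a-prenyl group instead of, or in addition to, the C-7 prenyl group. The electron-rich β-triketone enolate may be oxidised, and the new epoxide may be opened by the neighbouring enolate oxygen. Fallback, setting out from 13 and coming back at 15: 13 is treated with KHSO5 (as Oxone) and NaHCO3 in MeCN–water without added ketone. The 2-acetyl group is converted into its dioxirane F3, which can reach only the C-7 prenyl group (ketone-directed intramolecular epoxidation) and should give epoxy ketone F4. F4 would be separated from its epoxide epimer if the facial control exerted by C-2 is incomplete. MeMgBr/CeCl3 in THF at −78 °C should then add to the acetyl group of F4 faster than the trisubstituted epoxide reacts and give 15.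

3. Step 5. Aminomethylation may occur on the methyl side of the ketone or twice, elimination of dimethylamine may be incomplete, and the enone may oligomerise on concentration. Fallback, setting out from 5 and coming back at 10 (it also replaces steps 3 and 4): Rh2(OAc)4-catalysed O–H insertion of dimethyl (1-diazo-2-oxopropyl)phosphonate into the non-chelated 4-OH of 5 (CH2Cl2, rt) should give keto phosphonate F5. Horner–Wadsworth–Emmons olefination of F5 with aqueous formaldehyde and K2CO3 in THF should give the free bis-phenol enone F6. Acetylation (Ac2O, pyridine, 0 °C) should give 10.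

**Further compounds**

F1 | step 6 | colupulone, 3,5-dihydroxy-2-(2-methylpropanoyl)-4,6,6-tris(3-methylbut-2-en-1-yl)cyclohexa-2,4-dien-1-one (drawn as the tautomer used for the target) | CC(C)=CCC1(CC=C(C)C)C(O)=C(CC=C(C)C)C(=O)C(C(=O)C(C)C)=C1O
F2 | step 6 | colupulone mono-epoxide: one geminal prenyl group converted into the (R)-3,3-dimethyloxiran-2-ylmethyl group, quaternary carbon arranged as C-3a of 14 | CC(C)=CC[C@]1(C[C@H]2OC2(C)C)C(O)=C(CC=C(C)C)C(=O)C(C(=O)C(C)C)=C1O
F3 | step 8 | dioxirane of 13 (2-(3-methyldioxiran-3-yl) in place of 2-acetyl; not isolated) | CC(C)=CC[C@]12C[C@@H](C3(C)OO3)OC1=C(CC=C(C)C)C(=O)C(C(=O)C(C)C)=C2O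
F4 | step 8 | (2S,3aR)-2-acetyl-7-{[(2R)-3,3-dimethyloxiran-2-yl]methyl}-4-hydroxy-3a-(3-methylbut-2-en-1-yl)-5-(2-methylpropanoyl)-3,3a-dihydro-1-benzofuran-6(2H)-one | CC(C)=CC[C@]12C[C@@H](C(C)=O)OC1=C(C[C@H]1OC1(C)C)C(=O)C(C(=O)C(C)C)=C2O
F5 | step 5 | dimethyl {1-[3,5-dihydroxy-4-(2-methylpropanoyl)-2,6-bis(3-methylbut-2-en-1-yl)phenoxy]-2-oxopropyl}phosphonate (racemic) | CC(C)C(=O)c1c(O)c(CC=C(C)C)c(OC(C(C)=O)P(=O)(OC)OC)c(CC=C(C)C)c1O
F6 | step 5 | 3-[3,5-dihydroxy-4-(2-methylpropanoyl)-2,6-bis(3-methylbut-2-en-1-yl)phenoxy]but-3-en-2-one | CC(C)C(=O)c1c(O)c(CC=C(C)C)c(OC(=C)C(C)=O)c(CC=C(C)C)c1O
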